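With the arene numbered from the acetoxy carbon (C1) through the tridecyl carbon (C2) to the hydroxyl (C4) and methoxy (C6) carbons, the hindered C1–O bond is derived from a C1 acetyl group by Baeyer–Villiger insertion. C1 and C2 are then the sp carbons of an alkynyl methyl ketone. One Diels–Alder/aromatisation of this ynone with an oxygenated four-carbon diene (C3–C6) forms C2–C3 and C1–C6, builds the benzene ring and delivers all four substituents, the C4 oxygen silylated and the C6 oxygen methylated. The precursors are heptadec-3-yn-2-one and 3-(tert-butyldimethylsilyloxy)-1,1-dimethoxybuta-1,3-diene. The feature exploited is the C1(O)–C2(alkyl) edge flanked by the meta-related C4 and C6 oxygens.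

Key step: step 4

Remark: the target is achiral and no isolated compound of the main route carries a stereocentre, so no configuration has to be set.

Step 1
Reactants: 1 pentadec-1-yne; 2 N-methoxy-N-methylacetamide
Product: 5 heptadec-3-yn-2-one, via lithium pentadec-1-yn-1-ide 3 (not isolated), via lithium hemiaminal alkoxide 4 (not isolated)
Conditions: n-BuLi, THF, −78 °C; then 2, −78 to 0 °C; cold 1 M HCl quench
Reagents that add atoms: none
Why: Weinreb ketone synthesis on a lithium acetylide: the chelated tetrahedral adduct 4 persists until the acidic quench, so the ketone is never exposed to acetylide and cannot be attacked a second time as it would be with an acid chloride, while the cold acid quench keeps the released amine protonated and away from the ynone.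

Step 2
Reactants: 6 1,1-dimethoxyethene; 7 acetyl chloride
Product: 8 4,4-dimethoxybut-3-en-2-one
Conditions: 6 (2.1 equiv), Et2O, 0 °C to rt; distil
Reagents that add atoms: none
Why: C-acylation of a ketene acetal by an acid chloride (addition at the nucleophilic methylene carbon, then proton loss), with the second equivalent of the acetal taking up the HCl as methyl acetate and chloromethane, so that no amine base is present to turn acetyl chloride into ketene.

Step 3
Reactants: 8 4,4-dimethoxybut-3-en-2-one
Product: 9 3-(tert-butyldimethylsilyloxy)-1,1-dimethoxybuta-1,3-diene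
Conditions: TBSOTf, Et3N, Et2O, 0 °C to rt; pentane extraction, short-path distillation under argon
Reagents that add atoms: tert-butyldimethylsilyl trifluoromethanesulfonate (TBSOTf), CC(C)(C)[Si](C)(C)OS(=O)(=O)C(F)(F)F
Why: Silyl dienol ether formation by soft enolisation: O-silylation of the vinylogous carbonate carbonyl gives a dialkoxy-stabilised cation whose only acidic hydrogens are those of the methyl group, so triethylamine can deliver only the 2-silyloxydiene.

Step 4
Reactants: 9 3-(tert-butyldimethylsilyloxy)-1,1-dimethoxybuta-1,3-diene; 5 heptadec-3-yn-2-one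
Product: 11 1-[4-(tert-butyldimethylsilyloxy)-2-methoxy-6-tridecylphenyl]ethan-1-one, via ketal cycloadduct 10 (not isolated)
Conditions: 9 (2 equiv), PhMe, 100 °C, sealed tube, argon; concentrate; chromatography on Et3N-washed SiO2
Reagents that add atoms: none
Why: Thermal normal-electron-demand Diels–Alder reaction of an electron-rich ketene-acetal silyloxydiene with an acetylenic ketone, then aromatising loss of methanol from 10; the closest known reaction type is the cycloaddition–aromatisation of 1,1-dialkoxy-3-silyloxybutadienes with alkynyl ketones and esters, which gives resorcinol monoethers. The two σ-bonds form in one kinetic step but unequally: bonding is most advanced between the methylene end of the diene, where the acetal and silyloxy donors concentrate the HOMO, and the alkyne carbon bearing the tridecyl chain (β to the carbonyl, largest LUMO coefficient), while the bond from the dimethoxy carbon to the carbonyl-bearing alkyne carbon lags behind. The one new ring, the future benzene ring, is closed by intermolecular (4+2) cycloaddition, the diene carbons becoming C3–C6 and the alkyne carbons C2 and C1. No stereocentre arises; in 10 the dimethoxy carbon sits across the ring from the CH2 group, so a 1,4-elimination of methanol, paid for by aromatisation, leaves a single OMe at C6 and the silyl ether at C4 untouched. Regiochemistry is the only selectivity at stake, and the substrates dictate it: every donor on the diene reinforces nucleophilicity at the same end and the ynone has one acceptor, which places tridecyl beside C3–H and acetyl between tridecyl and methoxy. The tert-butyldimethylsilyl group is preferred to trimethylsilyl so that the C4 oxygen leaves the step protected, and the excess diene absorbs the methanol released.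

Step 5
Reactants: 11 1-[4-(tert-butyldimethylsilyloxy)-2-methoxy-6-tridecylphenyl]ethan-1-one
Product: 12 4-(tert-butyldimethylsilyloxy)-2-methoxy-6-tridecylphenyl acetate
Conditions: mCPBA, CH2Cl2, 0 °C to rt
Reagents that add atoms: 3-chloroperoxybenzoic acid (mCPBA), OOC(=O)c1cccc(Cl)c1
Why: Baeyer–Villiger oxidation: in the peracid adduct the electron-rich 2,4-dioxygenated aryl group migrates far more readily than methyl, so oxygen enters on the ring side to give the aryl acetate, and the silyl ether keeps the para oxygen from being oxidised towards a quinone.

Step 6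
Reactants: 12 4-(tert-butyldimethylsilyloxy)-2-methoxy-6-tridecylphenyl acetate
Product: 13 ardisiphenol D (4-hydroxy-2-methoxy-6-tridecylphenyl acetate)
Conditions: HF·pyridine, pyridine, THF, 0 °C to rt
Reagents that add atoms: none
Why: Desilylation of an aryl silyl ether driven by Si–F bond formation, run under mildly acidic HF·pyridine, which is not basic enough to cleave or transfer the aryl acetate as a fluoride salt such as Bu4NF might.

Compound list
1 | pentadec-1-yne | CCCCCCCCCCCCCC#C | starting material
2 | N-methoxy-N-methylacetamide | CON(C)C(C)=O | starting material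
3 | lithium pentadec-1-yn-1-ide | CCCCCCCCCCCCCC#[C-].[Li+] | intermediate (not isolated)
4 | lithium 2-[methoxy(methyl)amino]heptadec-3-yn-2-olate (racemic tetrahedral adduct) | CCCCCCCCCCCCCC#CC(C)([O-])N(C)OC.[Li+] | intermediate (not isolated)
5 | heptadec-3-yn-2-one | CCCCCCCCCCCCCC#CC(C)=O | intermediate
6 | 1,1-dimethoxyethene | C=C(OC)OC | starting material
7 | acetyl chloride | CC(Cl)=O | starting material
8 | 4,4-dimethoxybut-3-en-2-one | CC(=O)C=C(OC)OC | intermediate
9 | 3-(tert-butyldimethylsilyloxy)-1,1-dimethoxybuta-1,3-diene | COC(OC)=CC(=C)O[Si](C)(C)C(C)(C)C | intermediate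
10 | 1-[4-(tert-butyldimethylsilyloxy)-6,6-dimethoxy-2-tridecylcyclohexa-1,4-dien-1-yl]ethan-1-one | CCCCCCCCCCCCCC1=C(C(C)=O)C(OC)(OC)C=C(O[Si](C)(C)C(C)(C)C)C1 | intermediate (not isolated)
11 | 1-[4-(tert-butyldimethylsilyloxy)-2-methoxy-6-tridecylphenyl]ethan-1-one | CCCCCCCCCCCCCc1cc(O[Si](C)(C)C(C)(C)C)cc(OC)c1C(C)=O | intermediate
12 | 4-(tert-butyldimethylsilyloxy)-2-methoxy-6-tridecylphenyl acetate | CCCCCCCCCCCCCc1cc(O[Si](C)(C)C(C)(C)C)cc(OC)c1OC(C)=O | intermediate
13 | ardisiphenol D, 4-hydroxy-2-methoxy-6-tridecylphenyl acetate | CCCCCCCCCCCCCc1cc(O)cc(OC)c1OC(C)=O | target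

Total step count: 6.
Longest linear sequence: 5 steps (6 and 7 to 8, 9, 11, 12, 13); the alkyne branch (1 to 5) joins at step 4.

Steps most likely to fail

Step 4 (cycloaddition–aromatisation). The addition to the internal, alkyl-substituted triple bond may be slower than thermal decomposition or hydrolysis of the diene, or than its attack on the ketone carbonyl. The fallback uses a smaller, more electrophilic dienophile and homologates its formyl group afterwards. It sets out from alkyne 1. Lithiation to acetylide 3 (n-BuLi, THF, −78 °C) and formylation with DMF would pass through lithium 1-(dimethylamino)hexadec-2-yn-1-olate F1. An inverse quench into cold aqueous KH2PO4 would then give hexadec-2-ynal F2. Heating F2 with diene 9 in toluene should lead, through the ketal cycloadduct 4-(tert-butyldimethylsilyloxy)-6,6-dimethoxy-2-tridecylcyclohexa-1,4-diene-1-carbaldehyde F3 and loss of methanol, to 4-(tert-butyldimethylsilyloxy)-2-methoxy-6-tridecylbenzaldehyde F4. Addition of MeMgBr (THF, 0 °C) would give racemic 1-[4-(tert-butyldimethylsilyloxy)-2-methoxy-6-tridecylphenyl]ethan-1-ol F5. Oxidation with Dess–Martin periodinane (CH2Cl2, rt) comes back to the route at ketone 11.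

Step 5 (Baeyer–Villiger oxidation). Peracid addition to the twisted, doubly ortho-substituted ketone may be slow enough for electrophilic oxidation of the electron-rich ring, or for methyl migration, to compete. The fallback uses a formyl group as the latent oxygen and acetylates the single free phenol that results. It sets out from alkyne 1 and follows the preceding fallback through hexadec-2-ynal F2 as far as 4-(tert-butyldimethylsilyloxy)-2-methoxy-6-tridecylbenzaldehyde F4. The unhindered aldehyde should undergo Dakin-type oxidation with mCPBA (CH2Cl2, 0 °C) to 4-(tert-butyldimethylsilyloxy)-2-methoxy-6-tridecylphenyl formate F6. Brief methanolysis (MeOH, catalytic Et3N, 0 °C), which should leave the aryl silyl ether intact, would give 4-(tert-butyldimethylsilyloxy)-2-methoxy-6-tridecylphenol F7. Acetylation of its only free hydroxyl (Ac2O, pyridine, DMAP) comes back to the route at acetate 12.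

Step 2 (acylation of the ketene acetal). Chloride may capture the dimethoxycarbenium intermediate, with loss of chloromethane to give methyl acetoacetate, or acid may polymerise the ketene acetal before the wanted proton loss. The fallback builds the dimethoxy enone by substitution at a dichlorovinyl ketone. It sets out from acetyl chloride 7. AlCl3-promoted addition to 1,1-dichloroethene (CH2Cl2, 0 °C) would give 4,4,4-trichlorobutan-2-one F8, which loses HCl on distillation to 4,4-dichlorobut-3-en-2-one F9. Twofold addition–elimination with NaOMe (2 equiv, MeOH, 0 °C) replaces both vinylic chlorides and comes back to the route at enone 8.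

Further compounds
F1 | step 4 | lithium 1-(dimethylamino)hexadec-2-yn-1-olate (racemic) | CCCCCCCCCCCCCC#CC([O-])N(C)C.[Li+]
F2 | step 4 | hexadec-2-ynal | CCCCCCCCCCCCCC#CC=O
F3 | step 4 | 4-(tert-butyldimethylsilyloxy)-6,6-dimethoxy-2-tridecylcyclohexa-1,4-diene-1-carbaldehyde | CCCCCCCCCCCCCC1=C(C=O)C(OC)(OC)C=C(O[Si](C)(C)C(C)(C)C)C1
F4 | step 4 | 4-(tert-butyldimethylsilyloxy)-2-methoxy-6-tridecylbenzaldehyde | CCCCCCCCCCCCCc1cc(O[Si](C)(C)C(C)(C)C)cc(OC)c1C=O
F5 | step 4 | 1-[4-(tert-butyldimethylsilyloxy)-2-methoxy-6-tridecylphenyl]ethan-1-ol (racemic) | CCCCCCCCCCCCCc1cc(O[Si](C)(C)C(C)(C)C)cc(OC)c1C(C)O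
F6 | step 5 | 4-(tert-butyldimethylsilyloxy)-2-methoxy-6-tridecylphenyl formate | CCCCCCCCCCCCCc1cc(O[Si](C)(C)C(C)(C)C)cc(OC)c1OC=O
F7 | step 5 | 4-(tert-butyldimethylsilyloxy)-2-methoxy-6-tridecylphenol | CCCCCCCCCCCCCc1cc(O[Si](C)(C)C(C)(C)C)cc(OC)c1O
F8 | step 2 | 4,4,4-trichlorobutan-2-one | CC(=O)CC(Cl)(Cl)Cl
F9 | step 2 | 4,4-dichlorobut-3-en-2-one | CC(=O)C=C(Cl)Cl
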